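Remark on the chemistry: ring atoms are numbered as in isochroman-1-one (C1 carbonyl carbon, O2, C3, C4, C4a, C5–C8, C8a) and the side chain as C1'–C11' outward from C3. Propyne is assumed to be available as a compressed gas that is condensed into the flask.

## Analysis of the target

The target is a 3,4-dihydroisocoumarin: a benzo-fused δ-lactone (ring B: C1, O2, C3, C4, C4a, C8a) on a resorcinol ring (ring A: C4a–C8a) with free hydroxyls at C6 and C8, the latter hydrogen-bonded to the lactone carbonyl. C3 carries an unbranched undecyl chain with one secondary hydroxyl at C6'. There are two stereocentres, C3 (R) and C6' (S), separated by five methylene groups (C1'–C5'). Across this 1,7-relationship no substrate control is possible, so each centre must be set independently. The sensitive functions are the lactone (ring opening by base, and an O-alkyl bond at a stereocentre), the oxidisable resorcinol and the free secondary alcohol, which together argue against oxidising conditions late in the route. The difficulty is not the bicyclic core but the stereodefined, otherwise featureless tether between C3 and C6', where no functional group marks a place to cut. The strategy rests on the fact that C3 and C6' are both carbinol carbons whose inner neighbours C1' and C5' can each be the CH2 terminus of a monosubstituted epoxide. Both are then electrophiles, so the three carbons between them, C2'–C3'–C4', must be a 1,3-dinucleophile, and doubly metallated propyne is the simplest one. Because the arene enters as a 3,5-dioxygenated phenyl group with two equivalent ortho positions, the lactone carbon can be added afterwards without a choice between them.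

## Retrosynthetic reasoning

**16 ⇒ 15.** The two phenolic O–H bonds are traced back to methyl ethers. The key step exposes the arene to organolithium bases and a boron Lewis acid, and later steps to hydrogenation and palladium catalysis, so a robust ether is needed that is removed only at the end. The forward step must cleave two aryl–O–CH3 bonds without touching the lactone O-alkyl bond at C3 or the C6' carbinol.

**15 ⇒ 14.** The lactone is opened at C1–O2 and C1–C8a, so that C1 leaves as a one-carbon unit, the C3 oxygen reverts to a free hydroxyl and C8a carries bromine. Cutting here rather than at C4–C4a or O2–C3 returns an aryl group that is symmetric about the side chain, and it leaves the C3 stereocentre as a carbinol that is never an electrophile. The forward reaction is a palladium-catalysed carbonylation in which the C2 hydroxyl of 14 must capture the acyl metal species; the C8 hydroxyl could only form a twelve-membered ring.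

**14 ⇒ 13.** The C–Br bond is removed. In 13 the two ring positions ortho to the side chain are equivalent and each is para to one methoxy group and ortho to the other; the only other open position is flanked by both methoxy groups. Electrophilic bromination should therefore go ortho to the chain. A hydroxyl-directed C–H carbonylation of 13 under divalent palladium would reach 15 in one step. It is held in reserve because its silver oxidant and high temperature put two unprotected secondary carbinols at risk.

**13 ⇒ 12.** The C2'–C5' tetramethylene stretch is taken back to a C3'≡C4' triple bond. This puts a functional group in the middle of the tether and exposes the propyne unit. The forward step is a plain hydrogenation; neither carbinol is benzylic or propargylic, so no C–O bond is at risk.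

**12 ⇒ 5 + 9 + 8 (key disconnection).** Bonds C1'–C2' and C4'–C5' are cut. Each lies one carbon away from a carbinol, which is the retron of a terminal epoxide opened at its CH2. Cutting both leaves epoxides 5 and 8 as two electrophiles and the three-carbon unit 9 as a double nucleophile through its dianion 10. What is gained is full convergence: the skeleton is assembled from three small pieces in one flask, and both stereocentres arrive ready-made, because the substitutions occur at carbons that are not stereogenic. The forward reaction must use the two nucleophilic carbons of 10 in a fixed order. The sp3 carbanion opens 5 without help and gives 11. The remaining acetylide is inert to epoxides until a boron Lewis acid is added with 8.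

**5 ⇒ 4 ⇒ 1 + 2, and 8 ⇒ 7 ⇒ 6 + 2.** Both epoxides are traced to the same chiral C3 building block 2. A copper-catalysed Grignard opening at the oxirane CH2 of 2 (by 3, made from 1, or by 6) gives chlorohydrins 4 and 7, and base closes the new oxirane onto the former chloromethyl carbon. The stereogenic carbon is never attacked in either operation. One enantiomer of 2 therefore supplies C3 and C6' with the required sense, and the C–C bonds formed are the aryl–C4 bond and the C7'–C8' bond.

## Alternatives that were turned down

**Alternative 1:** Disconnection: the C4a–C8a bond of ring A is cut, which unfolds the resorcylate into the open-chain diketo-dioxinone A2.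
- Forward key step: mild base enolises A2, the dioxinone C5 (the future C8a) adds in aldol fashion to the ketone that becomes C4a, and loss of water with enolisation gives the acetonide-masked resorcylate A1.
- For: ring A forms with its oxygen pattern and carboxyl carbon already correct, so no halogenation, carbonylation or regiochemical question arises. The endgame is gentler too. Once the silyl groups are removed the C3 hydroxyl can attack the benzodioxinone carbonyl, which closes ring B and frees the C8 phenol in one event, and no methyl ether has to be cleaved. On the endgame this alternative is stronger than the chosen route.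
- Against: the cut is made in the only part of the molecule that can be bought. The 1,7-diol chain with both stereocentres still has to be built first, most simply by the epoxide chemistry used here. It must then be silylated twice, turned into an acyl donor and joined to a keto-dioxinone dianion by C-acylation. The resulting β,δ-diketo system is prone to premature cyclisation and retro-Claisen cleavage.
- Comparison: it needs at least five more linear steps and two protecting groups, spent on an arene that compound 1 supplies ready-made. The chosen strategy gives up the mild endgame for convergence and a commercial ring A.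

**Alternative 2:** Disconnection: bonds C4a–C5 and C8–C8a of ring A are cut as a [4+2] retron, giving the chain-bearing ynoate A4 and the bis(silyloxy)diene A5.
- Forward key step: thermal cycloaddition, with the nucleophilic CH terminus of A5 bonding to the β-carbon of A4. The bicyclo[2.2.2]octadiene then loses its gem-dimethyl two-carbon bridge in a retro-Diels–Alder step and aromatises to A3.
- For: the polarisation of both partners fixes the ring regiochemistry. The phenols emerge as labile trimethylsilyl ethers, and acid-mediated desilylation and lactonisation finish the target without Lewis-acid dealkylation. On the endgame it is again stronger than the chosen route.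
- Against: a β-alkyl ynoate is a poor dienophile, so prolonged heating at high temperature is to be expected. At such temperatures the propargylic CH2 next to the C5 silyloxy carbon of A4 invites alkyne–allene isomerisation. As in alternative 1, the whole stereodefined chain must precede the key step, here with two silyl ethers and an added alkyne carboxylation.
- Comparison: the synthesis of A4 is essentially the chosen route as far as a terminal alkyne, plus protection and carboxylation, and ring A is still to be made after that. It is several steps longer and places its most forcing step last, on the most advanced material. The chosen route places its risk where three small, cheap fragments meet.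

**Alternative 3:** Disconnection: bonds C4–C4a and O2–C3 of ring B are cut, giving the bromo acid A7 and the silyloxy diene A8.
- Forward key step: zerovalent palladium inserts into the C–Br bond of A7 and the aryl group adds to the terminal carbon of A8 (C4–C4a). The carboxylate then captures the π-allylpalladium at its inner terminus (O2–C3), which closes ring B and leaves an E-alkene. A chiral phosphine is to decide the configuration at C3 of A6.
- For: it is the most convergent of the three. Ring B, the lactone carbonyl and C3 arise in one step from an achiral arene, with no separate bromination or carbonylation. On this point it is stronger than the chosen route.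
- Against: the C3 configuration depends wholly on ligand control over a π-allyl with an unbranched alkyl substituent, whose faces interconvert by η3–η1–η3 equilibration, and the remote C6' centre gives no help. Any shortfall appears as the C3 epimer, a 1,7-diastereomer that is practically inseparable and hard even to detect. A8 still needs its own asymmetric entry to C6' (epoxide 8 would serve) and a stereodefined diene. Oxidative addition into the electron-rich A7 is slow. Three steps remain after the key step (alkene hydrogenation, desilylation, demethylation), including the same ether cleavage as the chosen route.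
- Comparison: the step count is similar. The chosen route takes both stereocentres from the single enantiopure building block 2 through substitutions that never touch a stereogenic carbon, so stereochemical purity depends on the starting material and not on catalyst performance.

Key step: step 5

## Route

Step 1
Reactants: 1 1-bromo-3,5-dimethoxybenzene; 2 (S)-epichlorohydrin [(S)-2-(chloromethyl)oxirane]
Product: 4 (S)-1-chloro-3-(3,5-dimethoxyphenyl)propan-2-ol, via 3,5-dimethoxyphenylmagnesium bromide 3 (not isolated)
Conditions: Mg, THF, reflux → rt; CuI (10 mol %), then 2, THF, −40 → 0 °C; aq. NH4Cl
Reagents that add atoms: none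
Why: Copper-catalysed Grignard opening of an epoxide: the arylcopper species attacks the unsubstituted oxirane carbon of 2 by SN2 faster than it displaces chloride, and the stereogenic carbon is not touched (still S, since CH2Cl outranks the new benzyl carbon).

Step 2
Reactants: 4 (S)-1-chloro-3-(3,5-dimethoxyphenyl)propan-2-ol
Product: 5 (S)-2-(3,5-dimethoxybenzyl)oxirane
Conditions: powdered NaOH, Et2O, 0 °C → rt
Reagents that add atoms: none
Why: Intramolecular Williamson etherification (3-exo-tet): the alkoxide displaces the primary chloride, and the stereocentre is the carbon bearing the nucleophilic oxygen, so it is retained as S.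

Step 3
Reactants: 6 n-butylmagnesium chloride; 2 (S)-epichlorohydrin
Product: 7 (S)-1-chloroheptan-2-ol
Conditions: CuI (10 mol %), THF, −40 → 0 °C; aq. NH4Cl
Reagents that add atoms: none
Why: The same copper-catalysed SN2 opening at the oxirane CH2 of 2, here with an alkyl Grignard reagent; the stereocentre is untouched and stays S.

Step 4
Reactants: 7 (S)-1-chloroheptan-2-ol
Product: 8 (S)-2-pentyloxirane
Conditions: powdered NaOH, Et2O, 0 °C → rt; distillation
Reagents that add atoms: none
Why: Intramolecular Williamson ring closure onto the chloromethyl carbon with retention at the carbinol carbon; the volatile epoxide is purified by distillation.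

Step 5
Reactants: 9 propyne; 5 (S)-2-(3,5-dimethoxybenzyl)oxirane; 8 (S)-2-pentyloxirane
Product: 12 (2R,8S)-1-(3,5-dimethoxyphenyl)tridec-5-yne-2,8-diol, via 1,3-dilithiopropyne 10 (not isolated), via dilithiated hexynol 11 (not isolated)
Conditions: 9 (1.2 equiv), n-BuLi (2.4 equiv), TMEDA (1.2 equiv), Et2O/hexane, −78 → 0 °C; 5 (1.0 equiv), THF, −78 → 0 °C; then −78 °C, BF3·OEt2 (4 equiv), 8 (1.5 equiv); H2O
Reagents that add atoms: none
Why: Proposed new method: two equivalents of n-BuLi with TMEDA remove first the acetylenic and then a propargylic proton of 9, and the dianion 10 carries a delocalised propargyl/allenyl carbanion far more basic and nucleophilic than its acetylide end; this carbon opens 5 by SN2 attack at the unsubstituted oxirane CH2 (bond C1'–C2') and leaves the lithium alkoxide acetylide 11. A lithium acetylide does not open an unactivated epoxide in ether solvents at or below 0 °C, so 11 neither consumes a second molecule of 5 nor reacts with 8 until BF3·OEt2 is added, whereupon the alkynyl trifluoroborate formed at −78 °C attacks the Lewis-acid-activated oxirane 8 at its CH2 (bond C4'–C5'). The closest known reaction types are the propargylic alkylation of 1,3-dilithiopropyne by terminal epoxides or alkyl halides with later capture of the remaining acetylide by a second electrophile, and the BF3·OEt2-promoted alkynylation of epoxides; what is new is running both in one flask with two different epoxides. No ring is closed and no stereocentre is created: C2 and C8 of 12 are the oxirane methine carbons of 5 and 8, whose C–O bonds are never broken, so both configurations are carried over (C2 is now named R only because the former oxirane CH2 drops below the benzyl carbon in priority; C8 stays S). The step needs site order between the two nucleophilic carbons, which the reactivity gap and the withheld Lewis acid provide; it needs propargyl rather than allenyl bonding in the first alkylation, the normal outcome for this dianion because the terminal sp carbon remains tied up as the acetylide; and it needs attack at the less hindered oxirane carbon in both openings, which monosubstituted epoxides favour strongly. BF3·OEt2 is charged in excess of what TMEDA and the C2 alkoxide bind, and the first stage is kept at or below 0 °C so that deprotonation at the benzylic CH2 or between the two methoxy groups does not compete.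

Step 6
Reactants: 12 (2R,8S)-1-(3,5-dimethoxyphenyl)tridec-5-yne-2,8-diol
Product: 13 (2R,8S)-1-(3,5-dimethoxyphenyl)tridecane-2,8-diol
Conditions: H2 (1 atm), 10 % Pd/C, EtOAc, rt
Reagents that add atoms: none
Why: Heterogeneous catalytic hydrogenation of the internal alkyne to the alkane; neither carbinol is benzylic or propargylic, so no C–O hydrogenolysis is expected and the stereocentres are not involved.

Step 7
Reactants: 13 (2R,8S)-1-(3,5-dimethoxyphenyl)tridecane-2,8-diol
Product: 14 (2R,8S)-1-(2-bromo-3,5-dimethoxyphenyl)tridecane-2,8-diol
Conditions: NBS (1.0 equiv), MeCN, 0 °C, dark
Reagents that add atoms: N-bromosuccinimide, O=C1CCC(=O)N1Br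
Why: Electrophilic aromatic bromination: the ring carbon ortho to the side chain is para to one methoxy group and ortho to the other and is less hindered than the carbon flanked by both methoxy groups, so monobromination there is expected, as with other 5-alkylresorcinol dimethyl ethers. The two ortho positions are equivalent, and the carbinols are inert to NBS at 0 °C on this time scale.

Step 8
Reactants: 14 (2R,8S)-1-(2-bromo-3,5-dimethoxyphenyl)tridecane-2,8-diol
Product: 15 (3R)-3-[(6S)-6-hydroxyundecyl]-6,8-dimethoxyisochroman-1-one
Conditions: Pd(OAc)2 (5 mol %), Xantphos (6 mol %), CO (1 atm), Et3N (3 equiv), toluene, 100 °C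
Reagents that add atoms: carbon monoxide, [C-]#[O+]
Why: Palladium-catalysed carbonylative lactonisation of an o-bromophenethyl alcohol: zerovalent palladium inserts into the C–Br bond, CO insertion gives the aroylpalladium bromide, and the C2 hydroxyl captures it to close the six-membered lactone, whereas the C8 hydroxyl could only form a twelve-membered ring. The C–O bond at the stereocentre is not broken, so C3 of 15 is R.

Step 9
Reactants: 15 (3R)-3-[(6S)-6-hydroxyundecyl]-6,8-dimethoxyisochroman-1-one
Product: 16 (3R)-6,8-dihydroxy-3-[(6S)-6-hydroxyundecyl]isochroman-1-one
Conditions: BBr3 (6 equiv), CH2Cl2, −78 → 0 °C; H2O quench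
Reagents that add atoms: none
Why: Lewis-acid cleavage of aryl methyl ethers: BBr3 coordinates the ether oxygens and bromide removes the methyl groups, the C8 ether (chelated to the lactone carbonyl) first and the C6 ether on warming. The lactone O-alkyl bond and the side-chain carbinol, held as its borate until the aqueous quench, are expected to survive at or below 0 °C, so both stereocentres are unchanged.

## Compound list

1 | 1-bromo-3,5-dimethoxybenzene | COc1cc(Br)cc(OC)c1 | starting material
2 | (S)-epichlorohydrin, (S)-2-(chloromethyl)oxirane | ClC[C@@H]1CO1 | starting material
3 | 3,5-dimethoxyphenylmagnesium bromide | COc1cc(OC)cc([Mg]Br)c1 | intermediate (not isolated)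
4 | (S)-1-chloro-3-(3,5-dimethoxyphenyl)propan-2-ol | COc1cc(OC)cc(C[C@H](O)CCl)c1 | intermediate
5 | (S)-2-(3,5-dimethoxybenzyl)oxirane | COc1cc(OC)cc(C[C@H]2CO2)c1 | intermediate
6 | n-butylmagnesium chloride | CCCC[Mg]Cl | starting material
7 | (S)-1-chloroheptan-2-ol | CCCCC[C@H](O)CCl | intermediate
8 | (S)-2-pentyloxirane | CCCCC[C@H]1CO1 | intermediate
9 | propyne | CC#C | starting material
10 | 1,3-dilithiopropyne | [Li]CC#C[Li] | intermediate (not isolated)
11 | lithium (2R)-1-(3,5-dimethoxyphenyl)-6-lithiohex-5-yn-2-olate (dilithiated hexynol) | COc1cc(OC)cc(C[C@H](O[Li])CCC#C[Li])c1 | intermediate (not isolated)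
12 | (2R,8S)-1-(3,5-dimethoxyphenyl)tridec-5-yne-2,8-diol | COc1cc(OC)cc(C[C@H](O)CCC#CC[C@@H](O)CCCCC)c1 | intermediate
13 | (2R,8S)-1-(3,5-dimethoxyphenyl)tridecane-2,8-diol | COc1cc(OC)cc(C[C@H](O)CCCCC[C@@H](O)CCCCC)c1 | intermediate
14 | (2R,8S)-1-(2-bromo-3,5-dimethoxyphenyl)tridecane-2,8-diol | COc1cc(OC)c(Br)c(C[C@H](O)CCCCC[C@@H](O)CCCCC)c1 | intermediate
15 | (3R)-3-[(6S)-6-hydroxyundecyl]-6,8-dimethoxyisochroman-1-one | CCCCC[C@H](O)CCCCC[C@@H]1Cc2cc(OC)cc(OC)c2C(=O)O1 | intermediate
16 | (3R)-6,8-dihydroxy-3-[(6S)-6-hydroxyundecyl]isochroman-1-one | CCCCC[C@H](O)CCCCC[C@@H]1Cc2cc(O)cc(O)c2C(=O)O1 | target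

## Step count and least certain steps

Total step count: 9. Longest linear sequence: 7 steps (steps 1, 2, 5, 6, 7, 8, 9, from compound 1); steps 3 and 4 form the second branch.

**Step 5 (key step, carries the new-method label).**
- What may go wrong: the second opening may stall because the C2 alkoxide and TMEDA compete with the acetylide and with 8 for the Lewis acid, leaving the acetylide unalkylated. In the first stage, base-induced isomerisation of 5 through benzylic deprotonation may compete with ring opening. Any excess of 10 also consumes part of 8.
- Fallback (known chemistry only), from 5, 8 and 9, returning at 12: the dianion 10 is used only for the first opening, which is established on its own. Water quench gives (R)-1-(3,5-dimethoxyphenyl)hex-5-yn-2-ol F1. Silylation (TBSCl, imidazole, DMF) gives tert-butyl{[(2R)-1-(3,5-dimethoxyphenyl)hex-5-yn-2-yl]oxy}dimethylsilane F2. Its lithium acetylide (n-BuLi, THF, −78 °C) is coupled with 8 under BF3·OEt2 in a standard epoxide alkynylation, free of alkoxide and diamine, to give (6S,12R)-12-(tert-butyldimethylsilyloxy)-13-(3,5-dimethoxyphenyl)tridec-8-yn-6-ol F3. TBAF in THF then returns 12. This costs three more steps but removes the competition for the Lewis acid.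

**Step 8.**
- What may go wrong: oxidative addition into the electron-rich C–Br bond, flanked by a methoxy group and the side chain, may be slow. Reductive loss of bromine or deposition of palladium metal under CO could then overtake carbonylation.
- Fallback, from 14, returning at 15: the carboxyl carbon is introduced through an organolithium instead of palladium. n-BuLi (2 equiv) converts 14 into its dialkoxide, t-BuLi (2 equiv) at −78 °C effects bromine–lithium exchange, and CO2 traps the aryllithium. Acidification gives 2-[(2R,8S)-2,8-dihydroxytridecyl]-4,6-dimethoxybenzoic acid F4, which closes to 15 with catalytic TsOH in toluene; the six-membered lactone is the only ring within reach.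

**Step 9.**
- What may go wrong: the C6 methyl ether, para to the carbonyl, is the slower one to cleave. At the temperature it needs, the dibromoboryl ether of the C6' carbinol may undergo substitution by bromide or elimination, and the lactone O-alkyl bond may be attacked.
- Fallback, from 15, returning at 16: the carbinol is masked before the ether cleavage. Ac2O, pyridine and DMAP give (6S)-1-[(3R)-6,8-dimethoxy-1-oxoisochroman-3-yl]undecan-6-yl acetate F5. BBr3 in CH2Cl2, which can now be run up to room temperature, gives (6S)-1-[(3R)-6,8-dihydroxy-1-oxoisochroman-3-yl]undecan-6-yl acetate F6. K2CO3 in methanol removes the acetate, and acidification to pH 3 recloses any lactone opened by methoxide, giving 16.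

**Step 7.**
- What may go wrong: loss of regiocontrol (attack at the carbon between the methoxy groups) or double bromination on the highly activated ring.
- Fallback, from 13, returning at 15 without passing through 14: hydroxyl-directed C–H carbonylation (Pd(OAc)2, an N-protected amino acid ligand such as Boc-L-leucine, AgOAc, Li2CO3, CO, CH2Cl2, sealed tube, 110 °C). The six-membered palladacycle anchored on the C2 hydroxyl can reach only the positions ortho to the side chain, so the regiochemical question disappears. It is a reserve rather than the first choice because oxidation of the two free carbinols by divalent palladium is its own hazard.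

## Further compounds

F1 | step 5 | (R)-1-(3,5-dimethoxyphenyl)hex-5-yn-2-ol | COc1cc(OC)cc(C[C@H](O)CCC#C)c1
F2 | step 5 | tert-butyl{[(2R)-1-(3,5-dimethoxyphenyl)hex-5-yn-2-yl]oxy}dimethylsilane | COc1cc(OC)cc(C[C@H](O[Si](C)(C)C(C)(C)C)CCC#C)c1
F3 | step 5 | (6S,12R)-12-(tert-butyldimethylsilyloxy)-13-(3,5-dimethoxyphenyl)tridec-8-yn-6-ol | COc1cc(OC)cc(C[C@H](O[Si](C)(C)C(C)(C)C)CCC#CC[C@@H](O)CCCCC)c1
F4 | step 8 | 2-[(2R,8S)-2,8-dihydroxytridecyl]-4,6-dimethoxybenzoic acid | COc1cc(OC)c(C(=O)O)c(C[C@H](O)CCCCC[C@@H](O)CCCCC)c1
F5 | step 9 | (6S)-1-[(3R)-6,8-dimethoxy-1-oxoisochroman-3-yl]undecan-6-yl acetate | CCCCC[C@H](OC(C)=O)CCCCC[C@@H]1Cc2cc(OC)cc(OC)c2C(=O)O1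
F6 | step 9 | (6S)-1-[(3R)-6,8-dihydroxy-1-oxoisochroman-3-yl]undecan-6-yl acetate | CCCCC[C@H](OC(C)=O)CCCCC[C@@H]1Cc2cc(O)cc(O)c2C(=O)O1
F0 | step 7 | none | none
A1 | alternative 1 | 5-[(2R,8S)-2,8-bis(tert-butyldimethylsilyloxy)tridecyl]-7-hydroxy-2,2-dimethyl-4H-benzo[d][1,3]dioxin-4-one | CC1(C)Oc2cc(O)cc(C[C@H](O[Si](C)(C)C(C)(C)C)CCCCC[C@@H](O[Si](C)(C)C(C)(C)C)CCCCC)c2C(=O)O1
A2 | alternative 1 | 6-[(6R,12S)-6,12-bis(tert-butyldimethylsilyloxy)-2,4-dioxoheptadecyl]-2,2-dimethyl-4H-1,3-dioxin-4-one | CC1(C)OC(CC(=O)CC(=O)C[C@H](O[Si](C)(C)C(C)(C)C)CCCCC[C@@H](O[Si](C)(C)C(C)(C)C)CCCCC)=CC(=O)O1
A3 | alternative 2 | methyl 2-[(2R,8S)-2,8-bis(tert-butyldimethylsilyloxy)tridecyl]-4,6-bis(trimethylsilyloxy)benzoate | COC(=O)c1c(O[Si](C)(C)C)cc(O[Si](C)(C)C)cc1C[C@H](O[Si](C)(C)C(C)(C)C)CCCCC[C@@H](O[Si](C)(C)C(C)(C)C)CCCCC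
A4 | alternative 2 | methyl (5R,11S)-5,11-bis(tert-butyldimethylsilyloxy)hexadec-2-ynoate | COC(=O)C#CC[C@H](O[Si](C)(C)C(C)(C)C)CCCCC[C@@H](O[Si](C)(C)C(C)(C)C)CCCCC
A5 | alternative 2 | 5,5-dimethyl-1,3-bis(trimethylsilyloxy)cyclohexa-1,3-diene | C[Si](C)(C)OC1=CC(O[Si](C)(C)C)=CC(C)(C)C1
A6 | alternative 3 | (S)-3-[(S,E)-6-(tert-butyldimethylsilyloxy)undec-1-en-1-yl]-6,8-dimethoxyisochroman-1-one | CCCCC[C@H](O[Si](C)(C)C(C)(C)C)CCC/C=C/[C@@H]1Cc2cc(OC)cc(OC)c2C(=O)O1
A7 | alternative 3 | 2-bromo-4,6-dimethoxybenzoic acid | COc1cc(Br)c(C(=O)O)c(OC)c1
A8 | alternative 3 | (S,E)-tert-butyldimethyl(trideca-10,12-dien-6-yloxy)silane | C=C/C=C/CCC[C@@H](O[Si](C)(C)C(C)(C)C)CCCCC
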